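(The constants used here belong to no real substance; the flask was simulated.)

Two questions stand here: the excess of X over Z at the end of each of the three flasks, and the shape of that row.

the same everywhere: J 10 mM; L 1.3 mM (held); Q 10 mM; time 40 min
- gamma: E 0.50 mM
- epsilon: E 1.0 mM
- theta: E 2.0 mM

    G + E + J → E + X (k1 = 19000 M⁻² min⁻¹)
    J ⇌ Q (k2 = 0.027 min⁻¹)
    G + E + Q → E + Z (k3 = 310 M⁻² min⁻¹)
    L ⇌ G, rate k4*(csat - [G]) (k4 = 0.23 min⁻¹, csat = 1.3 mM)

* excess of X over Z at the end for gamma, epsilon, theta, in this order
* the shape of the row from first to last (hardly changes / falls, then rises / rises all the way / rises, then falls / falls all the way)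

- E is single-handed; J and Q are mirror images of each other, charged as a racemate, each of them at the stated concentration
- at the start none of G is dissolved
- an excess is the difference of the two amounts in percent of their sum
- "hardly changes" means that all values lie within two and a half points (for a concentration: within two and a half percent of the largest)
- run time (gamma): 40 min

- We carry s = 61.3, the selectivity factor, meaning the rate constant of the step to X over that of the step to Z. G and E stand in both rates, so at any moment the rate to X over the rate to Z is s times J over Q.
- The first way holds J equal to Q. The excess is then s minus one over s plus one, a ceiling of 0.968 for gamma, and E does not enter it.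
- The second way lets J lag behind Q. L crosses into G with a half-life of 3.01 min, much shorter than the run, so we balance the crossing against the step to X with J at its charge. That gives G of 0.920 mM, 0.712 mM and 0.490 mM in gamma, epsilon and theta.
- J is then lost by a pseudo-first-order constant a, the product of the constant of that step, E and G. The interconversion of J and Q relaxes with constant λ = 0.0540 min⁻¹, so Q over J climbs towards one plus a over λ.
- Counting half-lives, the run holds 3.12 of them at 12.8 min each, and the mean lag over the run is a fraction 0.590 of its final value.
- The mean Q over J, called r, is therefore 1.10, 1.15 and 1.20. The excess, s minus r over s plus r, comes to 0.965, 0.963 and 0.961.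
- The two ways part by 0.64 percentage points at theta, and the first is the one that cheats: it sets r to one, while in theta a is 0.0186 min⁻¹, smaller than λ but not zero.
- Our row spans 0.34 points, inside the margin, so the shape we commit to is: hardly changes.
- The forecast gives 96.5 %, 96.3 %, 96 % and hardly changes, noting that “racemisation partly refills J”.
- The flasks give 96.5 %, 96.3 %, 96.0 % and hardly changes. In gamma the midpoint of the crossing's turnover lay at 15.3 min, and at that time the step to X used J at 0.33 of the forward rate from J to Q. At 40.0 min gamma held J 39.6 %, Q 45.6 % and G 0.971 mM. Read back through s, the excesses put the mean Q over J at 1.09 in gamma, against our 1.10, and at 1.25 in theta, against our 1.20. At 40.0 min theta held X 30.7 % and Z 0.623 %.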